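## Retrosynthetic overview

- End-group (carotenoid) numbering is used. The plan rests on the cyclohexene end group: gem-dimethyl C1, stereocentre C2 carrying side-chain carbon C1'', and the tetrasubstituted C5=C6 alkene. C2 bears the same three carbon arms (C1, C3, C1'') as C4 of (R)-limonene.
- C50 diol 20 ⇐ diester 19 (ester reduction) ⇐ twofold Wittig reaction at C11=C12 and C11'=C12' between two molecules of C20 phosphonium salt 15 and C10 dialdehyde 16.
- 15 ⇐ ionone-type keto ester 13 (vinyl addition at C9, then allylic transposition to the phosphonium salt).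
- 13 ⇐ acyclic dienone 12 by proton-initiated C1–C6 closure. This is the only ring-forming event; each six-membered ring is made before the two halves are joined.
- 12 ⇐ (R)-limonene 1: cleavage of the ring C=C, aldehyde-selective Wittig reaction (side-chain enoate), then ethynylation, Saucy–Marbet rearrangement and isomerisation at the methyl ketone.

Key step: step 7

Remark: centres and axes that are destroyed later (epoxide carbons of 2, carbinol carbons of 3, 7 and 14, allene axis of 11) are carried as mixtures and left undefined in the SMILES. Compounds 12 and 15 are drawn as their major (E) isomers; the (Z) isomers formed alongside converge in steps 7 and 10.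

## Route

Step 1
Reactants: 1 (R)-limonene
Product: 2 (4R)-limonene 1,2-oxide (cis/trans mixture)
Conditions: mCPBA (1.0 equiv), NaHCO3, CH2Cl2, 0 °C
Reagents that add atoms: mCPBA, O=C(OO)c1cccc(Cl)c1
Why: Prilezhaev epoxidation should occur at the more electron-rich trisubstituted ring alkene in preference to the 1,1-disubstituted isopropenyl group; the new epoxide centres are removed in step 2.

Step 2
Reactants: 2 (4R)-limonene 1,2-oxide
Product: 4 (3R)-6-oxo-3-(prop-1-en-2-yl)heptanal, via diol 3 (not isolated)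
Conditions: H5IO6 (1.1 equiv), THF/H2O, 0 °C → rt; used crude
Reagents that add atoms: water, O
Why: Acid-mediated hydrolysis of the epoxide to the diol and Malaprade glycol cleavage by periodic acid run in the same pot; the stereocentre is not α to either new carbonyl group and should keep its configuration.

Step 3
Reactants: 4 (3R)-6-oxo-3-(prop-1-en-2-yl)heptanal; 5 ethyl 2-(triphenylphosphoranylidene)propanoate
Product: 6 ethyl (2E,5R)-2-methyl-8-oxo-5-(prop-1-en-2-yl)non-2-enoate
Conditions: 5 (1.05 equiv), CH2Cl2, 0 °C → rt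
Reagents that add atoms: none
Why: Wittig olefination with a stabilised ylide is selective for the aldehyde over the methyl ketone at room temperature and should give the (E)-trisubstituted enoate.

Step 4
Reactants: 6 ethyl (2E,5R)-2-methyl-8-oxo-5-(prop-1-en-2-yl)non-2-enoate
Product: 7 ethyl (2E,5R)-8-hydroxy-2,8-dimethyl-5-(prop-1-en-2-yl)dec-2-en-9-ynoate (C8 epimers)
Conditions: HC≡CMgBr (1.3 equiv), THF, 0 °C; H2O quench
Reagents that add atoms: ethynylmagnesium bromide, C#C[Mg]Br
Why: Grignard 1,2-addition of the alkynyl nucleophile to the methyl ketone should be much faster than attack on the α-methyl-substituted enoate at 0 °C; the carbinol centre forms unselectively and is destroyed in step 5.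

Step 5
Reactants: 7 ethyl (2E,5R)-8-hydroxy-2,8-dimethyl-5-(prop-1-en-2-yl)dec-2-en-9-ynoate; 8 2-methoxypropene
Product: 11 ethyl (2E,5R)-2,8-dimethyl-12-oxo-5-(prop-1-en-2-yl)trideca-2,8,9-trienoate, via mixed ketal 9 (not isolated), via propargyl isopropenyl ether 10 (not isolated)
Conditions: 8 (3 equiv), p-TsOH·H2O (0.2 mol %), toluene, sealed tube, 90 °C; Et3N quench
Reagents that add atoms: none
Why: Saucy–Marbet reaction: acid-catalysed addition of the tertiary propargylic alcohol to 2-methoxypropene, loss of methanol to the propargyl isopropenyl ether and [3,3]-sigmatropic (propargyl Claisen) rearrangement should give the β-ketoallene, as in the conversion of dehydrolinalool into pseudoionone.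

Step 6
Reactants: 11 ethyl (2E,5R)-2,8-dimethyl-12-oxo-5-(prop-1-en-2-yl)trideca-2,8,9-trienoate
Product: 12 ethyl (2E,5R,8E,10E)-2,8-dimethyl-12-oxo-5-(prop-1-en-2-yl)trideca-2,8,10-trienoate
Conditions: NaOEt (0.1 equiv), EtOH, 0 °C
Reagents that add atoms: none
Why: Base-mediated prototropic isomerisation of the β-ketoallene gives the conjugated dienone; catalytic ethoxide matches the ethyl ester, and the 8E/8Z mixture expected at the new trisubstituted alkene is of no consequence for step 7.

Step 7
Reactants: 12 ethyl (2E,5R,8E,10E)-2,8-dimethyl-12-oxo-5-(prop-1-en-2-yl)trideca-2,8,10-trienoate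
Product: 13 ethyl (2E)-2-methyl-4-[(1R)-2,2,4-trimethyl-3-[(1E)-3-oxobut-1-en-1-yl]cyclohex-3-en-1-yl]but-2-enoate
Conditions: 95% H2SO4 (6 equiv), CH2Cl2, −15 °C, short contact time; poured onto ice
Reagents that add atoms: none
Why: Markovnikov protonation of the isopropenyl CH2 of 12 gives the tertiary C1 carbocation, which is captured by C6 of the C5=C6 alkene (C1–C6 bond) in a 6-endo-trig closure through a chair-like transition state; the C5 cation then loses the C6 proton, and the strong acid holds the ring alkene in the tetrasubstituted C5=C6 position conjugated with the enone. The closest known reaction type is the H2SO4 cyclization of pseudoionone to β-ionone and of its C2-methyl homologues to irones, and both the 8E and 8Z isomers of 12 should converge on 13. No new stereocentre is formed, since C6 ends sp2, so the only stereochemical demand is that C2 keep the configuration brought from limonene. This requires ring closure to outrun a 1,2-hydride shift from C2 to C1 or loss of the C2 proton; low temperature favours the closure, and in H2SO4 the enoate is O-protonated, which places positive charge on C2'' two bonds from C2 and so disfavours a cation at C2 relative to C1. Site selectivity of protonation follows from the isopropenyl group being the only isolated, electron-rich alkene; the enoate and dienone C=C bonds are deactivated by their protonated carbonyl groups. The ethyl enoate is non-nucleophilic and should survive the short exposure to cold acid.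

Step 8
Reactants: 13 ethyl (2E)-2-methyl-4-[(1R)-2,2,4-trimethyl-3-[(1E)-3-oxobut-1-en-1-yl]cyclohex-3-en-1-yl]but-2-enoate
Product: 14 ethyl (2E)-4-[(1R)-3-[(1E)-3-hydroxy-3-methylpenta-1,4-dien-1-yl]-2,2,4-trimethylcyclohex-3-en-1-yl]-2-methylbut-2-enoate (carbinol epimers)
Conditions: CH2=CHMgBr (1.2 equiv), THF, −30 °C; H2O quench
Reagents that add atoms: vinylmagnesium bromide, C=C[Mg]Br
Why: 1,2-addition of the vinyl Grignard reagent to the dienone carbonyl group, as in the preparation of vinyl-β-ionol, should outpace attack on the enoate at −30 °C; the carbinol centre is lost in step 9.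

Step 9
Reactants: 14 ethyl (2E)-4-[(1R)-3-[(1E)-3-hydroxy-3-methylpenta-1,4-dien-1-yl]-2,2,4-trimethylcyclohex-3-en-1-yl]-2-methylbut-2-enoate
Product: 15 {(2E,4E)-5-[(5R)-5-[(2E)-4-ethoxy-3-methyl-4-oxobut-2-en-1-yl]-2,6,6-trimethylcyclohex-1-en-1-yl]-3-methylpenta-2,4-dien-1-yl}triphenylphosphonium bromide
Conditions: PPh3·HBr (1.05 equiv), EtOH, rt, dark
Reagents that add atoms: triphenylphosphine hydrobromide, [Br-].[PH+](c1ccccc1)(c1ccccc1)c1ccccc1
Why: SN1-type ionisation of the tertiary doubly allylic alcohol and capture of the pentadienyl cation by PPh3 at the primary terminus (allylic transposition) gives the Wittig salt, the standard route to C15-type polyenyl phosphonium salts; ethanol as solvent avoids ester exchange.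

Step 10
Reactants: 15 C20 phosphonium bromide (2.2 equiv); 16 (2E,4E,6E)-2,7-dimethylocta-2,4,6-trienedial
Product: 19 diethyl (2E,2'E)-4,4'-[(2R,2'R)-β,β-carotene-2,2'-diyl]bis(2-methylbut-2-enoate), via ylide 17 (not isolated), via C30 aldehyde 18 (not isolated)
Conditions: NaOEt (1.05 equiv per 15), EtOH/CH2Cl2, 0 °C → rt, Ar, dark; then reflux in EtOH and crystallisation
Reagents that add atoms: none
Why: Twofold Wittig olefination of the semi-stabilised polyenyl ylide with the dialdehyde forms the C11=C12 and C11'=C12' bonds; Z isomers at these disubstituted bonds are expected to equilibrate thermally to the all-E polyene, as is usual in carotenoid synthesis, and ethoxide as base leaves the ethyl esters unchanged.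

Step 11
Reactants: 19 diethyl (2E,2'E)-4,4'-[(2R,2'R)-β,β-carotene-2,2'-diyl]bis(2-methylbut-2-enoate)
Product: 20 (2R,2'R)-2,2'-bis[(2E)-4-hydroxy-3-methylbut-2-en-1-yl]-β,β-carotene (CNP0359519.1)
Conditions: i-Bu2AlH (5 equiv), CH2Cl2, −78 → −40 °C; aq. KNaC4H4O6 work-up, Ar, dark
Reagents that add atoms: none
Why: i-Bu2AlH should reduce both α,β-unsaturated esters by 1,2-hydride delivery to the allylic alcohols at low temperature without touching the polyene, and the C2 and C2' centres are not involved.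

## Compound list

1 | (R)-limonene | CC1=CC[C@@H](CC1)C(C)=C | starting material
2 | (4R)-1-methyl-4-(prop-1-en-2-yl)-7-oxabicyclo[4.1.0]heptane (limonene 1,2-oxide, cis/trans mixture) | CC12CC[C@H](CC1O2)C(C)=C | intermediate
3 | (4R)-1-methyl-4-(prop-1-en-2-yl)cyclohexane-1,2-diol | CC1(O)CC[C@H](CC1O)C(C)=C | intermediate (not isolated)
4 | (3R)-6-oxo-3-(prop-1-en-2-yl)heptanal | CC(=O)CC[C@H](CC=O)C(C)=C | intermediate
5 | ethyl 2-(triphenylphosphoranylidene)propanoate | CCOC(=O)C(C)=P(c1ccccc1)(c1ccccc1)c1ccccc1 | starting material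
6 | ethyl (2E,5R)-2-methyl-8-oxo-5-(prop-1-en-2-yl)non-2-enoate | CC(=O)CC[C@H](C/C=C(\C)C(=O)OCC)C(C)=C | intermediate
7 | ethyl (2E,5R)-8-hydroxy-2,8-dimethyl-5-(prop-1-en-2-yl)dec-2-en-9-ynoate (C8 epimers) | C#CC(C)(O)CC[C@H](C/C=C(\C)C(=O)OCC)C(C)=C | intermediate
8 | 2-methoxypropene | COC(C)=C | starting material
9 | ethyl (2E,5R)-8-[(2-methoxypropan-2-yl)oxy]-2,8-dimethyl-5-(prop-1-en-2-yl)dec-2-en-9-ynoate | C#CC(C)(OC(C)(C)OC)CC[C@H](C/C=C(\C)C(=O)OCC)C(C)=C | intermediate (not isolated)
10 | ethyl (2E,5R)-2,8-dimethyl-5-(prop-1-en-2-yl)-8-(prop-1-en-2-yloxy)dec-2-en-9-ynoate | C#CC(C)(OC(C)=C)CC[C@H](C/C=C(\C)C(=O)OCC)C(C)=C | intermediate (not isolated)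
11 | ethyl (2E,5R)-2,8-dimethyl-12-oxo-5-(prop-1-en-2-yl)trideca-2,8,9-trienoate | CC(=O)CC=C=C(C)CC[C@H](C/C=C(\C)C(=O)OCC)C(C)=C | intermediate
12 | ethyl (2E,5R,8E,10E)-2,8-dimethyl-12-oxo-5-(prop-1-en-2-yl)trideca-2,8,10-trienoate | CC(=O)/C=C/C=C(\C)CC[C@H](C/C=C(\C)C(=O)OCC)C(C)=C | intermediate
13 | ethyl (2E)-2-methyl-4-[(1R)-2,2,4-trimethyl-3-[(1E)-3-oxobut-1-en-1-yl]cyclohex-3-en-1-yl]but-2-enoate | CC(=O)/C=C/C1=C(C)CC[C@H](C/C=C(\C)C(=O)OCC)C1(C)C | intermediate
14 | ethyl (2E)-4-[(1R)-3-[(1E)-3-hydroxy-3-methylpenta-1,4-dien-1-yl]-2,2,4-trimethylcyclohex-3-en-1-yl]-2-methylbut-2-enoate | C=CC(C)(O)/C=C/C1=C(C)CC[C@H](C/C=C(\C)C(=O)OCC)C1(C)C | intermediate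
15 | {(2E,4E)-5-[(5R)-5-[(2E)-4-ethoxy-3-methyl-4-oxobut-2-en-1-yl]-2,6,6-trimethylcyclohex-1-en-1-yl]-3-methylpenta-2,4-dien-1-yl}triphenylphosphonium bromide | C(/C=C(C)/C=C/C1=C(C)CC[C@H](C/C=C(\C)C(=O)OCC)C1(C)C)[P+](c1ccccc1)(c1ccccc1)c1ccccc1.[Br-] | intermediate
16 | (2E,4E,6E)-2,7-dimethylocta-2,4,6-trienedial | O=C/C(C)=C/C=C/C=C(C)/C=O | starting material
17 | ylide of 15 (triphenylphosphonium polyenylide) | [CH-](/C=C(C)/C=C/C1=C(C)CC[C@H](C/C=C(\C)C(=O)OCC)C1(C)C)[P+](c1ccccc1)(c1ccccc1)c1ccccc1 | intermediate (not isolated)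
18 | ethyl (2E)-2-methyl-4-[(2R)-12'-oxo-12'-apo-β-caroten-2-yl]but-2-enoate (C30 aldehyde) | O=C/C(C)=C/C=C/C=C(C)/C=C/C=C(C)/C=C/C1=C(C)CC[C@H](C/C=C(\C)C(=O)OCC)C1(C)C | intermediate (not isolated)
19 | diethyl (2E,2'E)-4,4'-[(2R,2'R)-β,β-carotene-2,2'-diyl]bis(2-methylbut-2-enoate) | CC1=C(/C=C/C(C)=C/C=C/C(C)=C/C=C/C=C(C)/C=C/C=C(C)/C=C/C2=C(C)CC[C@H](C/C=C(\C)C(=O)OCC)C2(C)C)C(C)(C)[C@@H](C/C=C(\C)C(=O)OCC)CC1 | intermediate
20 | (2R,2'R)-2,2'-bis[(2E)-4-hydroxy-3-methylbut-2-en-1-yl]-β,β-carotene | CC1=C(/C=C/C(C)=C/C=C/C(C)=C/C=C/C=C(C)/C=C/C=C(C)/C=C/C2=C(C)CC[C@H](C/C=C(\C)CO)C2(C)C)C(C)(C)[C@@H](C/C=C(\C)CO)CC1 | target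

## Step count and risks

Total step count: 11. Longest linear sequence: 11 steps, from (R)-limonene 1 to 20.

Steps most likely to fail:

1. Step 7. The C2 configuration may be lost through a 1,2-hydride shift or proton loss at the C1 cation before ring closure, and the isopropenyl CH2 terminus may close onto C5 of the protonated dienone instead. The fallback avoids any carbocation next to C2; it sets out from 7 and comes back at 13.
   - Palladium-hydride reductive cyclization of the 1,7-enyne 7 (Pd2(dba)3·CHCl3, P(o-tol)3, AcOH, Et3SiH, toluene, 40 °C) would join the internal alkyne carbon (C6) to the internal isopropenyl carbon (C1) in a 6-exo carbopalladation. The neopentyl alkylpalladium intermediate has no β-hydrogen and is reduced to the second C1 methyl group, giving ethyl (2E)-4-[(1R)-4-hydroxy-2,2,4-trimethyl-3-methylidenecyclohexyl]-2-methylbut-2-enoate F1.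
   - Oxidative 1,3-transposition of this tertiary allylic alcohol with pyridinium chlorochromate [C5H5NH][CrO3Cl] in CH2Cl2 (Babler–Dauben oxidation) would give the cyclocitral-type aldehyde ethyl (2E)-4-[(1R)-3-formyl-2,2,4-trimethylcyclohex-3-en-1-yl]-2-methylbut-2-enoate F2.
   - Claisen–Schmidt condensation of F2 with acetone (NaOEt, acetone/EtOH) would then give 13.

2. Step 10. The second olefination may stay incomplete, Z double bonds may form at C11=C12 and C11'=C12', and the base may degrade the dialdehyde. The fallback replaces the phosphonium ylide by a phosphonate carbanion; it sets out from 14 and comes back at 19.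
   - PBr3 (Et2O, −10 °C) would convert 14 with allylic transposition into the primary allylic bromide ethyl (2E)-4-[(1R)-3-[(1E,3E)-5-bromo-3-methylpenta-1,3-dien-1-yl]-2,2,4-trimethylcyclohex-3-en-1-yl]-2-methylbut-2-enoate F3.
   - Michaelis–Arbuzov reaction with P(OEt)3 (90 °C) would give the phosphonate ethyl (2E)-4-[(1R)-3-[(1E,3E)-5-(diethoxyphosphoryl)-3-methylpenta-1,3-dien-1-yl]-2,2,4-trimethylcyclohex-3-en-1-yl]-2-methylbut-2-enoate F4.
   - Twofold Horner–Wadsworth–Emmons olefination of 16 with F4 (KOtBu, THF, −30 °C → rt) is expected to be more E-selective and to give 19.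

3. Step 5. At 90 °C under acid, dehydration of the tertiary propargylic alcohol to an enyne and protonation of the isopropenyl group may compete with ketal exchange and rearrangement. The fallback is acid-free; it sets out from 7 and comes back at 11.
   - Thermal acetoacetylation of 7 with 2,2,6-trimethyl-4H-1,3-dioxin-4-one (xylene, 135 °C, acetone distilled off) would give the acetoacetate ethyl (2E,5R)-2,8-dimethyl-8-[(3-oxobutanoyl)oxy]-5-(prop-1-en-2-yl)dec-2-en-9-ynoate F5.
   - Further heating to 160 °C would bring about the Carroll rearrangement to the allenic β-keto acid (8R,10E)-2-acetyl-12-ethoxy-5,11-dimethyl-12-oxo-8-(prop-1-en-2-yl)dodeca-3,4,10-trienoic acid F6, which loses CO2 to give 11.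

## Further compounds

F1 | step 7 | ethyl (2E)-4-[(1R)-4-hydroxy-2,2,4-trimethyl-3-methylidenecyclohexyl]-2-methylbut-2-enoate (C4 epimers) | C=C1C(C)(O)CC[C@H](C/C=C(\C)C(=O)OCC)C1(C)C
F2 | step 7 | ethyl (2E)-4-[(1R)-3-formyl-2,2,4-trimethylcyclohex-3-en-1-yl]-2-methylbut-2-enoate | O=CC1=C(C)CC[C@H](C/C=C(\C)C(=O)OCC)C1(C)C
F3 | step 10 | ethyl (2E)-4-[(1R)-3-[(1E,3E)-5-bromo-3-methylpenta-1,3-dien-1-yl]-2,2,4-trimethylcyclohex-3-en-1-yl]-2-methylbut-2-enoate | BrC/C=C(C)/C=C/C1=C(C)CC[C@H](C/C=C(\C)C(=O)OCC)C1(C)C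
F4 | step 10 | ethyl (2E)-4-[(1R)-3-[(1E,3E)-5-(diethoxyphosphoryl)-3-methylpenta-1,3-dien-1-yl]-2,2,4-trimethylcyclohex-3-en-1-yl]-2-methylbut-2-enoate | CCOP(=O)(OCC)C/C=C(C)/C=C/C1=C(C)CC[C@H](C/C=C(\C)C(=O)OCC)C1(C)C
F5 | step 5 | ethyl (2E,5R)-2,8-dimethyl-8-[(3-oxobutanoyl)oxy]-5-(prop-1-en-2-yl)dec-2-en-9-ynoate | C#CC(C)(OC(=O)CC(C)=O)CC[C@H](C/C=C(\C)C(=O)OCC)C(C)=C
F6 | step 5 | (8R,10E)-2-acetyl-12-ethoxy-5,11-dimethyl-12-oxo-8-(prop-1-en-2-yl)dodeca-3,4,10-trienoic acid | CC(=O)C(C(=O)O)C=C=C(C)CC[C@H](C/C=C(\C)C(=O)OCC)C(C)=C
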